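The isoflavone is cut across ring C at O1–C8a and C4–C4a. These two bonds end on adjacent carbons of ring A, which carries oxygen only at C6 and C7, so both can be made on a symmetric 4,5-dioxygenated benzyne. One fluoride-triggered operation joins a 4,5-bis(benzyloxy)-2-silylaryl triflate to the Z enol of a formylated 3,4,5-trimethoxyphenylacetate: O-arylation, then acylation of the aryl anion, closes the pyranone. The symmetric aryne removes any regiochemical question. The 6- and 7-oxygens are told apart afterwards through the higher acidity of the 7-hydroxyl, para to the C4 carbonyl.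

Key step: step 5

Remark: enol 11 is drawn as its hydrogen-bonded Z form; it equilibrates with the E enol and the aldehyde tautomer, all of which give the same enolate under the conditions of step 5.

Step 1
Reactants: 1 3,4-bis(benzyloxy)benzaldehyde
Product: 3 3,4-bis(benzyloxy)phenol, via 3,4-bis(benzyloxy)phenyl formate 2 (not isolated)
Conditions: mCPBA, CH2Cl2, 0 °C to rt; then aq KOH, MeOH, 0 °C; aq HCl work-up
Reagents that add atoms: meta-chloroperoxybenzoic acid, O=C(OO)c1cccc(Cl)c1
Why: Baeyer–Villiger (Dakin-type) oxidation, in which the electron-rich aryl group migrates in preference to hydride and the aryl formate is then cleaved by base, the benzyl ethers being inert to both stages.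

Step 2
Reactants: 3 3,4-bis(benzyloxy)phenol
Product: 4 2-bromo-4,5-bis(benzyloxy)phenol
Conditions: NBS (1.0 equiv), CH2Cl2, −20 to 0 °C, dark
Reagents that add atoms: N-bromosuccinimide, O=C1CCC(=O)N1Br
Why: electrophilic aromatic bromination directed ortho by the hydroxyl (para position blocked), which should go to the open ortho site that is also para to a benzyloxy group and not to the site flanked by two oxygens.

Step 3
Reactants: 4 2-bromo-4,5-bis(benzyloxy)phenol
Product: 7 4,5-bis(benzyloxy)-2-(trimethylsilyl)phenyl trifluoromethanesulfonate, via aryl trimethylsilyl ether 5 (not isolated), via lithium 2-silylphenoxide 6 (not isolated)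
Conditions: HMDS, THF, reflux, then evaporation; n-BuLi, THF, −78 °C; Tf2O, −78 °C to rt
Reagents that add atoms: hexamethyldisilazane, C[Si](C)(C)N[Si](C)(C)C; trifluoromethanesulfonic anhydride, O=S(=O)(OS(=O)(=O)C(F)(F)F)C(F)(F)F
Why: O-silylation, bromine–lithium exchange with anionic 1,3 O-to-C silyl shift (retro-Brook rearrangement) and O-triflation of the resulting phenoxide in one pot, the exchange at −78 °C being much faster than benzylic deprotonation of the benzyl ethers.

Step 4
Reactants: 8 methyl 2-(3,4,5-trimethoxyphenyl)acetate; 9 methyl formate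
Product: 11 methyl (Z)-3-hydroxy-2-(3,4,5-trimethoxyphenyl)prop-2-enoate, via sodium enolate 10 (not isolated)
Conditions: NaH, HCO2Me (excess), THF, 0 °C to rt; aq HCl work-up
Reagents that add atoms: none
Why: crossed Claisen condensation (C-formylation) with a formate that cannot enolise, driven by deprotonation of the product to its stabilised enolate, with matching methyl esters so that ester exchange is without consequence.

Step 5
Reactants: 7 4,5-bis(benzyloxy)-2-(trimethylsilyl)phenyl trifluoromethanesulfonate; 11 methyl (Z)-3-hydroxy-2-(3,4,5-trimethoxyphenyl)prop-2-enoate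
Product: 13 6,7-bis(benzyloxy)-3-(3,4,5-trimethoxyphenyl)-4H-chromen-4-one, via 4,5-bis(benzyloxy)benzyne 12 (not isolated)
Conditions: CsF (4 equiv), THF, 65 °C
Reagents that add atoms: none
Why: Proposed new method: fluoride attacks silicon in 7 and loss of triflate releases aryne 12; the enolate of 11 adds through its formyl-derived oxygen (O1–C8a), and the aryl anion thus placed on the neighbouring carbon attacks the cis ester carbonyl (C4a–C4) and expels methoxide, which the hydrogen fluoride formed on enolisation neutralises. The closest known reaction type is the CsF-mediated annulation of arynes with methyl salicylates to xanthones, for which 11 is the open-chain analogue. Ring C closes by a 6-exo-trig addition–elimination of the aryl carbanion at the ester carbonyl. No stereocenter is created. The step needs O- rather than C-arylation of the ambident enolate and a cis arrangement of aryl ether and ester: the fully substituted, aryl-conjugated alpha carbon is hindered towards the aryne, and THF should keep the cesium enolate as a chelated U-shaped (Z) contact ion pair, whereas an E adduct cannot cyclise and is only protonated. Since 12 is symmetric, either orientation of addition leads to the same 6,7-bis(benzyloxy) product, so no regiochemical control is required.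

Step 6
Reactants: 13 6,7-bis(benzyloxy)-3-(3,4,5-trimethoxyphenyl)-4H-chromen-4-one
Product: 14 6,7-dihydroxy-3-(3,4,5-trimethoxyphenyl)-4H-chromen-4-one
Conditions: H2 (1 atm), 10% Pd/C, THF–MeOH, rt
Reagents that add atoms: none
Why: catalytic hydrogenolysis of both benzyl aryl ethers, which should be faster than reduction of the vinylogous-ester C2–C3 double bond and leaves the methyl ethers untouched.

Step 7
Reactants: 14 6,7-dihydroxy-3-(3,4,5-trimethoxyphenyl)-4H-chromen-4-one
Product: 15 7-(benzyloxy)-6-hydroxy-3-(3,4,5-trimethoxyphenyl)-4H-chromen-4-one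
Conditions: BnBr (1.05 equiv), KHCO3, DMF, 40 °C
Reagents that add atoms: benzyl bromide, BrCc1ccccc1
Why: Williamson etherification under a weak base that ionises only the 7-hydroxyl (para to the C4 carbonyl, a vinylogous acid), so alkylation should occur at O7 and leave the 6-hydroxyl free.

Step 8
Reactants: 15 7-(benzyloxy)-6-hydroxy-3-(3,4,5-trimethoxyphenyl)-4H-chromen-4-one
Product: 16 7-(benzyloxy)-6-methoxy-3-(3,4,5-trimethoxyphenyl)-4H-chromen-4-one
Conditions: MeI, K2CO3, acetone, reflux
Reagents that add atoms: iodomethane, CI
Why: Williamson O-methylation of the only remaining free phenol.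

Step 9
Reactants: 16 7-(benzyloxy)-6-methoxy-3-(3,4,5-trimethoxyphenyl)-4H-chromen-4-one
Product: 17 7-hydroxy-6-methoxy-3-(3,4,5-trimethoxyphenyl)-4H-chromen-4-one
Conditions: H2 (1 atm), 10% Pd/C, EtOAc–MeOH, rt
Reagents that add atoms: none
Why: catalytic hydrogenolysis of the single benzyl aryl ether, which should release the 7-hydroxyl without affecting the four methyl ethers or the pyranone.

Compound list
1 | 3,4-bis(benzyloxy)benzaldehyde | O=Cc1ccc(OCc2ccccc2)c(OCc2ccccc2)c1 | starting material
2 | 3,4-bis(benzyloxy)phenyl formate | O=COc1ccc(OCc2ccccc2)c(OCc2ccccc2)c1 | intermediate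
3 | 3,4-bis(benzyloxy)phenol | Oc1ccc(OCc2ccccc2)c(OCc2ccccc2)c1 | intermediate
4 | 2-bromo-4,5-bis(benzyloxy)phenol | Oc1cc(OCc2ccccc2)c(OCc2ccccc2)cc1Br | intermediate
5 | [2-bromo-4,5-bis(benzyloxy)phenoxy]trimethylsilane | C[Si](C)(C)Oc1cc(OCc2ccccc2)c(OCc2ccccc2)cc1Br | intermediate
6 | lithium 4,5-bis(benzyloxy)-2-(trimethylsilyl)phenoxide | [Li+].[O-]c1cc(OCc2ccccc2)c(OCc2ccccc2)cc1[Si](C)(C)C | intermediate
7 | 4,5-bis(benzyloxy)-2-(trimethylsilyl)phenyl trifluoromethanesulfonate | C[Si](C)(C)c1cc(OCc2ccccc2)c(OCc2ccccc2)cc1OS(=O)(=O)C(F)(F)F | intermediate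
8 | methyl 2-(3,4,5-trimethoxyphenyl)acetate | COC(=O)Cc1cc(OC)c(OC)c(OC)c1 | starting material
9 | methyl formate | COC=O | starting material
10 | sodium (Z)-3-methoxy-3-oxo-2-(3,4,5-trimethoxyphenyl)prop-1-en-1-olate | [Na+].COC(=O)/C(=C\[O-])c1cc(OC)c(OC)c(OC)c1 | intermediate
11 | methyl (Z)-3-hydroxy-2-(3,4,5-trimethoxyphenyl)prop-2-enoate | COC(=O)/C(=C\O)c1cc(OC)c(OC)c(OC)c1 | intermediate
12 | 4,5-bis(benzyloxy)benzyne | C1#CC=C(OCc2ccccc2)C(OCc2ccccc2)=C1 | intermediate
13 | 6,7-bis(benzyloxy)-3-(3,4,5-trimethoxyphenyl)-4H-chromen-4-one | COc1cc(-c2coc3cc(OCc4ccccc4)c(OCc4ccccc4)cc3c2=O)cc(OC)c1OC | intermediate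
14 | 6,7-dihydroxy-3-(3,4,5-trimethoxyphenyl)-4H-chromen-4-one | COc1cc(-c2coc3cc(O)c(O)cc3c2=O)cc(OC)c1OC | intermediate
15 | 7-(benzyloxy)-6-hydroxy-3-(3,4,5-trimethoxyphenyl)-4H-chromen-4-one | COc1cc(-c2coc3cc(OCc4ccccc4)c(O)cc3c2=O)cc(OC)c1OC | intermediate
16 | 7-(benzyloxy)-6-methoxy-3-(3,4,5-trimethoxyphenyl)-4H-chromen-4-one | COc1cc(-c2coc3cc(OCc4ccccc4)c(OC)cc3c2=O)cc(OC)c1OC | intermediate
17 | 7-hydroxy-6-methoxy-3-(3,4,5-trimethoxyphenyl)-4H-chromen-4-one | COc1cc2c(=O)c(-c3cc(OC)c(OC)c(OC)c3)coc2cc1O | target

Total step count: 9 steps.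
Longest linear sequence: 8 steps (1 → 3 → 4 → 7 → 13 → 14 → 15 → 16 → 17; the arylacetate branch joins at step 5).

Steps most likely to fail

1. Step 5 (key step). Three processes may compete with ring closure:
- arylation of the enolate at carbon, followed by attack of the aryl anion on the formyl group and fragmentation;
- formation of the enol ether with the aryl anion remote from the ester (E geometry), so that it is merely protonated;
- quenching of the aryl anion before it acylates.

Fallback, by the established deoxybenzoin route to isoflavones: ester 8 is saponified (LiOH, THF–H2O) to 3,4,5-trimethoxyphenylacetic acid F1. F1 acylates commercial benzene-1,2,4-triol in BF3·OEt2 at 80 °C (Friedel–Crafts acylation ortho to one hydroxyl and para to another) to give 1-(2,4,5-trihydroxyphenyl)-2-(3,4,5-trimethoxyphenyl)ethan-1-one F2. Formylative ring closure of F2 with DMF, BF3·OEt2 and MsCl inserts C2 and gives diol 14, where the route is rejoined. Steps 1–3 and 6 are then not needed.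

2. Step 7. Discrimination between the two phenolic oxygens may be incomplete, or a second alkylation may occur. Fallback without a protecting group, using the known alkylation of catechol dianions at the oxygen meta to a carbonyl group: diol 14 is converted with NaH (2.2 equiv) in DMF at 0 °C into its disodium 6,7-diolate F3 and treated with MeI (1.0 equiv). In the dianion the 6-oxide, the conjugate base of the weaker acid, is the stronger nucleophile, so methylation should take place at O6. Acidic work-up gives target 17 directly, and steps 8 and 9 fall away.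

3. Step 2. The very electron-rich phenol may be brominated twice or oxidised. Fallback by reversing the order of operations: aldehyde 1 is brominated first (Br2, NaOAc, AcOH, rt), para to the 3-benzyloxy group, to give 2-bromo-4,5-bis(benzyloxy)benzaldehyde F4; the deactivating formyl group should stop the reaction at monobromination. Baeyer–Villiger oxidation (mCPBA, CH2Cl2) gives 2-bromo-4,5-bis(benzyloxy)phenyl formate F5, and cleavage with aq KOH in MeOH returns bromophenol 4.

Further compounds
F1 | step 5 | 3,4,5-trimethoxyphenylacetic acid | OC(=O)Cc1cc(OC)c(OC)c(OC)c1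
F2 | step 5 | 1-(2,4,5-trihydroxyphenyl)-2-(3,4,5-trimethoxyphenyl)ethan-1-one | COc1cc(CC(=O)c2cc(O)c(O)cc2O)cc(OC)c1OC
F3 | step 7 | disodium 4-oxo-3-(3,4,5-trimethoxyphenyl)-4H-chromene-6,7-diolate | [Na+].[Na+].COc1cc(-c2coc3cc([O-])c([O-])cc3c2=O)cc(OC)c1OC
F4 | step 2 | 2-bromo-4,5-bis(benzyloxy)benzaldehyde | O=Cc1cc(OCc2ccccc2)c(OCc2ccccc2)cc1Br
F5 | step 2 | 2-bromo-4,5-bis(benzyloxy)phenyl formate | O=COc1cc(OCc2ccccc2)c(OCc2ccccc2)cc1Br
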